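If the target stays close to equilibrium with substrate and dissolved gas, a single balance of gas reckons this flask.

substrate 0.062 M; gas phase 5.2 mM (held); time 40 min

    gas phase ⇌ dissolved gas, rate k1*(csat - [dissolved gas]) (k1 = 0.00572 s⁻¹, csat = 5.2 mM)
    dissolved gas + target → over-reacted product (k2 = 0.224 M⁻¹ s⁻¹)
    substrate + dissolved gas ⇌ target (K3 = 60.0 M⁻¹, k3 = 0.360 M⁻¹ s⁻¹)
    2 substrate → self-condensation product (k4 = 5.09 × 10⁻⁵ M⁻¹ s⁻¹)

- percentages count the substrate that a species holds: one self-condensation product counts as two
- for a step with 2 of a species take k times the square, and two of it per event
- at the start none of the gas is dissolved
- run time (flask): 40 min

* how much target there is at 40 min, in percent of the substrate charged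
* concentration of dissolved gas in solution at 40 min, in percent of saturation

The forward addition takes dissolved gas down with a half-life of 0.518 min at the charge, shorter than the 40 min of the run, so we assume a pre-equilibrium: target equals K, the equilibrium constant of addition, times substrate times dissolved gas. Each over-reacted product costs two dissolved gas, one to form the target and one to destroy it, so with target steady the fraction of saturation s obeys: one minus s equals N times s squared. Here N, the gas-demand number, is two times the over-reaction constant times K times substrate times saturation, over the transfer coefficient: 1.52 at the charge. That gives s = 54.7%. Taking the supply at that s as the mean over the run delivers gas worth 52.2% of the substrate charged; over-reacted product holds two gas per substrate and target one, so with about 12.6% target we lose 32.4% of the substrate, N falls to 1.02, s rises to 61.4%, and we commit to 13.0% target.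

The forecast says 12.4% and 63%, holding that "gas transfer is roughly balanced by over-reaction"; our target stands above its figure and our gas below.

The flask gives 12.3% target and 63.7% of saturation, within the forecast's margins. Dissolved gas is then made 1.01 times as fast as it is used, each step taken net, and with all amounts held it takes a reading at 5.34 min or 120 min to move the target by 5 points. With the 69% of substrate left, N becomes 1.04 and s 61.1%.

For the same flask left until 2.5 h, with 26.4% of substrate left, N gives s = 76.6%, hence 3.98 mM dissolved gas and 6.30% target. The simulation gives 4.12 mM and 5.76%.

(The numbers are those of an exercise; no experiment stands behind them.)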